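**Plan**
1. Retrosynthesis: the three CH2OH groups are traced back to ethyl esters. The C2–C3 bond of each of the two 2,3-dihydrobenzofuran rings is then cut, which opens the target to a linear tris-aryl bis(benzyl aryl ether). Last, the two ArO–CH2Ar bonds and the cinnamate C=C are cut, giving vanillin (ring A) and two molecules of 5-iodovanillin (rings B and C).
2. Enabling feature: in each five-membered ring, C2 is a benzylic ether CH (O1–C2H–aryl, aryl para-oxygenated) and C3 is a benzylic carbon bearing a one-carbon substituent. With that substituent as CO2Et, C3 can be a donor/acceptor carbene lying 1,5 to the hydridic C2–H across O1/C7a/C3a.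
3. Forward: two Mitsunobu etherifications join rings A, B and C. Both aryl iodides are exchanged for diazoacetate units, and one twofold carbene C–H insertion closes the outer ring (between rings A and B) and the inner ring (between rings B and C).
4. Stereochemistry: the chiral dirhodium carboxylate sets both C2 centres (R). Both C3 centres are then equilibrated to trans from C2 (thermodynamic control). The E-alkene comes from a stabilised Wittig reaction. Ester reduction and desilylation finish the route.

Key step: step 8

Remark: the (S)-tert-leucinate catalyst Rh2(S-PTTL)4 is assumed to deliver the 2R centres; if its sense of induction proves opposite, the mirror-image catalyst Rh2(R-PTTL)4 is used with no other change.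

**Step 1**
Reactants: 1 vanillin
Product: 2 3-methoxy-4-(triisopropylsilyloxy)benzaldehyde
Conditions: TIPSCl, imidazole, DMF, rt
Reagents that add atoms: triisopropylsilyl chloride, CC(C)[Si](Cl)(C(C)C)C(C)C
Why: Imidazole-promoted O-silylation of the phenol gives a bulky aryl silyl ether that should survive the later amine bases and hydrides and keeps ring A from phenoxide/quinone methide chemistry until the end.

**Step 2**
Reactants: 2 3-methoxy-4-(triisopropylsilyloxy)benzaldehyde
Product: 3 [3-methoxy-4-(triisopropylsilyloxy)phenyl]methanol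
Conditions: NaBH4, MeOH–THF, 0 °C
Reagents that add atoms: none
Why: Borohydride reduction of the aryl aldehyde to the benzylic alcohol should leave the aryl silyl ether untouched at 0 °C.

**Step 3**
Reactants: 3 [3-methoxy-4-(triisopropylsilyloxy)phenyl]methanol; 4 5-iodovanillin
Product: 5 3-iodo-5-methoxy-4-{[3-methoxy-4-(triisopropylsilyloxy)benzyl]oxy}benzaldehyde
Conditions: PPh3, DIAD, THF, 0 °C to rt
Reagents that add atoms: none
Why: Mitsunobu etherification of the acidic phenol (ortho-iodo, para-formyl) with the primary benzylic alcohol forms the ring A–ring B ether without having to isolate a labile para-silyloxybenzyl halide.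

**Step 4**
Reactants: 5 3-iodo-5-methoxy-4-{[3-methoxy-4-(triisopropylsilyloxy)benzyl]oxy}benzaldehyde
Product: 6 (3-iodo-5-methoxy-4-{[3-methoxy-4-(triisopropylsilyloxy)benzyl]oxy}phenyl)methanol
Conditions: NaBH4, MeOH–THF, 0 °C
Reagents that add atoms: none
Why: Borohydride reduction of the aldehyde gives the ring B benzylic alcohol; the aryl iodide, benzyl ether and silyl ether are inert to it.

**Step 5**
Reactants: 4 5-iodovanillin; 7 ethyl (triphenylphosphoranylidene)acetate
Product: 8 ethyl (E)-3-(4-hydroxy-3-iodo-5-methoxyphenyl)acrylate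
Conditions: toluene, 90 °C
Reagents that add atoms: ethyl (triphenylphosphoranylidene)acetate (7), CCOC(=O)C=P(c1ccccc1)(c1ccccc1)c1ccccc1
Why: Wittig olefination with a stabilised ylide tolerates the free phenol and should give the E-cinnamate, which later becomes the (E)-allylic alcohol side chain.

**Step 6**
Reactants: 6 (3-iodo-5-methoxy-4-{[3-methoxy-4-(triisopropylsilyloxy)benzyl]oxy}phenyl)methanol; 8 ethyl (E)-3-(4-hydroxy-3-iodo-5-methoxyphenyl)acrylate
Product: 9 ethyl (E)-3-{3-iodo-4-[(3-iodo-5-methoxy-4-{[3-methoxy-4-(triisopropylsilyloxy)benzyl]oxy}benzyl)oxy]-5-methoxyphenyl}acrylate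
Conditions: PPh3, DIAD, THF, 0 °C to rt
Reagents that add atoms: none
Why: A second Mitsunobu etherification joins ring B to the acidic ring C phenol; the beta-aryl acrylate is too unreactive to intercept the phosphine.

**Step 7**
Reactants: 9 the bis(aryl iodide) from step 6; 10 ethyl diazoacetate
Product: 11 ethyl (E)-3-{3-(1-diazo-2-ethoxy-2-oxoethyl)-4-[(3-(1-diazo-2-ethoxy-2-oxoethyl)-5-methoxy-4-{[3-methoxy-4-(triisopropylsilyloxy)benzyl]oxy}benzyl)oxy]-5-methoxyphenyl}acrylate
Conditions: Pd(PPh3)4 (10 mol %), Ag2CO3, Et3N, toluene, rt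
Reagents that add atoms: ethyl diazoacetate (10), CCOC(=O)C=[N+]=[N-]
Why: Cross-coupling of aryl iodides with the C–H bond of a diazoacetate under zerovalent palladium (oxidative addition, silver/amine-assisted palladation of the diazo carbon, reductive elimination with the diazo group retained) should put the carbene precursor on both rings at room temperature, where Heck coupling and direct arylation of the benzyl ethers do not compete.

**Step 8**
Reactants: 11 the bis(aryl diazoacetate) from step 7
Product: 14 ethyl (2R,3S)-2-{(2R,3S)-3-(ethoxycarbonyl)-7-methoxy-2-[3-methoxy-4-(triisopropylsilyloxy)phenyl]-2,3-dihydrobenzofuran-5-yl}-5-[(E)-3-ethoxy-3-oxoprop-1-enyl]-7-methoxy-2,3-dihydrobenzofuran-3-carboxylate (cis,cis), via outer-ring-closed monodiazo ester 12 (not isolated), via inner-ring-closed monodiazo ester 13 (not isolated)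
Conditions: Rh2(S-PTTL)4 (dirhodium tetrakis[N-phthaloyl-(S)-tert-leucinate], 2 mol %), toluene, −60 °C, slow addition of 11
Reagents that add atoms: none
Why: The divalent rhodium catalyst expels N2 from each aryl diazoacetate to give an electrophilic donor/acceptor carbenoid at the future C3, which inserts through a concerted, asynchronous three-centre (hydride-shift-like) transition state into the O–CH2–aryl C–H bond five atoms away and so forms the C3–C2 bond; the closest known reaction type is the enantioselective intramolecular C–H insertion of ortho-benzyloxy aryldiazoacetates to cis-2-aryl-2,3-dihydrobenzofuran-3-carboxylates under chiral dirhodium tetracarboxylates, here run twice in one molecule. Each of the two five-membered rings (outer ring between rings A and B, inner ring between rings B and C, in either order by way of 12 or 13) closes by a 1,5-C–H insertion, that is, a five-membered ring closure in which the carbene carbon attacks an sp3 C–H bond. Each C2 (R) is controlled by the chiral carboxylate ligands, which select one of the two enantiotopic benzylic hydrogens, and each C3 should arise cis to the C2 aryl group from the compact insertion transition state (kinetic; corrected in step 9). The step needs site selectivity (1,5-insertion over carbene dimerisation, cyclopropanation of the cinnamate and arene cycloaddition) and the same sense of induction in both events; the substrate secures this because each carbene can reach exactly one C–H bond, that bond is doubly activated (alpha to oxygen and benzylic to a para-oxygenated arene), the cinnamate is electron-poor and trans-disubstituted, and no O–H or N–H is present. Because the two centres are set independently by the catalyst, a mis-insertion should end up mainly in a separable diastereomer, so the major diastereomer is expected to be enriched in enantiopurity (statistical amplification).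

**Step 9**
Reactants: 14 the cis,cis-diester from step 8
Product: 15 ethyl (2R,3R)-2-{(2R,3R)-3-(ethoxycarbonyl)-7-methoxy-2-[3-methoxy-4-(triisopropylsilyloxy)phenyl]-2,3-dihydrobenzofuran-5-yl}-5-[(E)-3-ethoxy-3-oxoprop-1-enyl]-7-methoxy-2,3-dihydrobenzofuran-3-carboxylate (trans,trans)
Conditions: DBU, MeCN, 50 °C
Reagents that add atoms: none
Why: Base-mediated thermodynamic epimerisation through the ester enolates should move both C3 esters trans to the C2 aryl groups while C2 is untouched; ring opening by loss of the aryloxide would be the reverse of a 5-endo-trig closure and is stereoelectronically slow, and the non-nucleophilic amidine should not cleave the silyl ether.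

**Step 10**
Reactants: 15 the trans,trans-diester from step 9
Product: 16 (E)-3-[(2R,3S)-3-(hydroxymethyl)-2-{(2R,3S)-3-(hydroxymethyl)-7-methoxy-2-[3-methoxy-4-(triisopropylsilyloxy)phenyl]-2,3-dihydrobenzofuran-5-yl}-7-methoxy-2,3-dihydrobenzofuran-5-yl]prop-2-en-1-ol
Conditions: i-Bu2AlH (excess), CH2Cl2, −78 to 0 °C; aq. potassium sodium tartrate
Reagents that add atoms: none
Why: Hydride reduction with DIBAL-H converts the two ring esters into the CH2OH groups and the cinnamate, by 1,2-reduction only, into the (E)-allylic alcohol; the C3 descriptor changes from R to S by priority only, not in space.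

**Step 11**
Reactants: 16 the silyl-protected triol from step 10
Product: 17 (E)-3-[(2R,3S)-2-{(2R,3S)-2-(4-hydroxy-3-methoxyphenyl)-3-(hydroxymethyl)-7-methoxy-2,3-dihydrobenzofuran-5-yl}-3-(hydroxymethyl)-7-methoxy-2,3-dihydrobenzofuran-5-yl]prop-2-en-1-ol (CNP0250921.1)
Conditions: Bu4NF, AcOH, THF, 0 °C
Reagents that add atoms: none
Why: Fluoride-mediated cleavage of the aryl silyl ether, buffered with acetic acid so that no free phenoxide builds up (which could open the outer ring through a quinone methide), should release the guaiacyl phenol and leave the allylic alcohol and benzylic ethers alone.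

**Compound list**
1 | vanillin (4-hydroxy-3-methoxybenzaldehyde) | COc1cc(C=O)ccc1O | starting material
2 | 3-methoxy-4-(triisopropylsilyloxy)benzaldehyde | COc1cc(C=O)ccc1O[Si](C(C)C)(C(C)C)C(C)C | intermediate
3 | [3-methoxy-4-(triisopropylsilyloxy)phenyl]methanol | COc1cc(CO)ccc1O[Si](C(C)C)(C(C)C)C(C)C | intermediate
4 | 5-iodovanillin (4-hydroxy-3-iodo-5-methoxybenzaldehyde) | COc1cc(C=O)cc(I)c1O | starting material
5 | 3-iodo-5-methoxy-4-{[3-methoxy-4-(triisopropylsilyloxy)benzyl]oxy}benzaldehyde | COc1cc(C=O)cc(I)c1OCc1ccc(O[Si](C(C)C)(C(C)C)C(C)C)c(OC)c1 | intermediate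
6 | (3-iodo-5-methoxy-4-{[3-methoxy-4-(triisopropylsilyloxy)benzyl]oxy}phenyl)methanol | COc1cc(CO)cc(I)c1OCc1ccc(O[Si](C(C)C)(C(C)C)C(C)C)c(OC)c1 | intermediate
7 | ethyl (triphenylphosphoranylidene)acetate | CCOC(=O)C=P(c1ccccc1)(c1ccccc1)c1ccccc1 | starting material
8 | ethyl (E)-3-(4-hydroxy-3-iodo-5-methoxyphenyl)acrylate | CCOC(=O)/C=C/c1cc(I)c(O)c(OC)c1 | intermediate
9 | ethyl (E)-3-{3-iodo-4-[(3-iodo-5-methoxy-4-{[3-methoxy-4-(triisopropylsilyloxy)benzyl]oxy}benzyl)oxy]-5-methoxyphenyl}acrylate | CCOC(=O)/C=C/c1cc(I)c(OCc2cc(I)c(OCc3ccc(O[Si](C(C)C)(C(C)C)C(C)C)c(OC)c3)c(OC)c2)c(OC)c1 | intermediate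
10 | ethyl diazoacetate | CCOC(=O)C=[N+]=[N-] | starting material
11 | bis(aryl diazoacetate): 9 with each iodine replaced by C(=N2)CO2Et | CCOC(=O)/C=C/c1cc(C(=[N+]=[N-])C(=O)OCC)c(OCc2cc(C(=[N+]=[N-])C(=O)OCC)c(OCc3ccc(O[Si](C(C)C)(C(C)C)C(C)C)c(OC)c3)c(OC)c2)c(OC)c1 | intermediate
12 | outer-ring-closed monodiazo ester: (2R,3S)-cis-dihydrobenzofuran between rings A and B, ring C still carrying the diazo ester and linked through OCH2 | COc1cc([C@@H]2Oc3c(OC)cc(COc4c(OC)cc(/C=C/C(=O)OCC)cc4C(=[N+]=[N-])C(=O)OCC)cc3[C@@H]2C(=O)OCC)ccc1O[Si](C(C)C)(C(C)C)C(C)C | intermediate (not isolated)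
13 | inner-ring-closed monodiazo ester: (2R,3S)-cis-dihydrobenzofuran between rings B and C, ring B still carrying the diazo ester and the ring A benzyl ether | COc1cc(COc2c(OC)cc([C@@H]3Oc4c(OC)cc(/C=C/C(=O)OCC)cc4[C@@H]3C(=O)OCC)cc2C(=[N+]=[N-])C(=O)OCC)ccc1O[Si](C(C)C)(C(C)C)C(C)C | intermediate (not isolated)
14 | cis,cis-diester, (2R,3S) in both dihydrobenzofurans (full name in step 8) | COc1cc([C@@H]2Oc3c(OC)cc([C@@H]4Oc5c(OC)cc(/C=C/C(=O)OCC)cc5[C@@H]4C(=O)OCC)cc3[C@@H]2C(=O)OCC)ccc1O[Si](C(C)C)(C(C)C)C(C)C | intermediate
15 | trans,trans-diester, (2R,3R) in both dihydrobenzofurans (full name in step 9) | COc1cc([C@@H]2Oc3c(OC)cc([C@@H]4Oc5c(OC)cc(/C=C/C(=O)OCC)cc5[C@H]4C(=O)OCC)cc3[C@H]2C(=O)OCC)ccc1O[Si](C(C)C)(C(C)C)C(C)C | intermediate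
16 | triisopropylsilyl ether of the target, (2R,3S) in both dihydrobenzofurans, E-alkene (full name in step 10) | COc1cc([C@@H]2Oc3c(OC)cc([C@@H]4Oc5c(OC)cc(/C=C/CO)cc5[C@H]4CO)cc3[C@H]2CO)ccc1O[Si](C(C)C)(C(C)C)C(C)C | intermediate
17 | CNP0250921.1, (2R,3S) in both dihydrobenzofurans, trans,trans, E-alkene (full name in step 11) | COc1cc([C@@H]2Oc3c(OC)cc([C@@H]4Oc5c(OC)cc(/C=C/CO)cc5[C@H]4CO)cc3[C@H]2CO)ccc1O | target

**Step count**
Total steps: 11. Longest linear sequence: 10 steps (1, 2, 3, 4, 6, 7, 8, 9, 10, 11); step 5 is the side branch.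

**Steps most likely to fail**

Step 8 (twofold C–H insertion). The two carbene centres may interfere with each other, through intermolecular carbene/diazo coupling or through lower facial discrimination in the second insertion once the first ring is present. This would leave stereoisomer mixtures that cannot be purified at the bis-cyclised stage. The fallback closes one ring at a time with purification in between. It sets out from 5: coupling with 10 [Pd(PPh3)4, Ag2CO3, Et3N, toluene, rt; the aldehyde is inert to the diazoacetate under amine base] gives the monodiazo aldehyde F2. Rh2(S-PTTL)4 in toluene at −60 °C closes the outer ring to the cis-dihydrobenzofuran aldehyde F3, which can be purified and enriched by crystallisation. NaBH4 in EtOH at −20 °C gives the benzylic alcohol F4. Mitsunobu etherification with 8 gives the aryl iodide F5, and a second coupling with 10 delivers 12. Here the route is rejoined: 12 needs only the single, inner-ring insertion under the step 8 conditions to reach 14. Any C3 epimer formed on the way converges in step 9.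

Step 7 (twofold coupling with the diazoacetate). The second coupling at the hindered ortho-alkoxy iodide may stall, or palladium may strip N2 from the product and cause carbene dimerisation. The fallback separates carbon–carbon bond formation from diazo installation. It sets out from 9: a twofold Negishi-type coupling with the Reformatsky reagent BrZnCH2CO2Et [Pd2(dba)3, XPhos, THF, 50 °C, zerovalent palladium catalysis] gives the bis(ethyl arylacetate) F1. Regitz diazo transfer (4-acetamidobenzenesulfonyl azide, DBU, MeCN, 0 °C to rt) then gives 11, where the route is rejoined.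

Step 9 (epimerisation). Proton exchange at the hindered tertiary C3–H may be too slow with DBU, and more forcing base risks loss of the silyl group followed by ring opening and scrambling at C2. The fallback epimerises at the aldehyde oxidation level, where a mild amine suffices. It sets out from 14: i-Bu2AlH (CH2Cl2, −78 to 0 °C) gives the cis,cis-triol F6. Dess–Martin periodinane (NaHCO3, CH2Cl2, 0 °C) gives the cis,cis-trialdehyde F7. Et3N in CH2Cl2 at rt equilibrates the acidic alpha-aryl aldehydes to the trans,trans-trialdehyde F8. Luche reduction (NaBH4, CeCl3·7H2O, MeOH, −40 °C) returns all three aldehydes to alcohols and rejoins the route at 16.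

**Further compounds**
F1 | step 7 | ethyl (E)-3-{3-(2-ethoxy-2-oxoethyl)-4-[(3-(2-ethoxy-2-oxoethyl)-5-methoxy-4-{[3-methoxy-4-(triisopropylsilyloxy)benzyl]oxy}benzyl)oxy]-5-methoxyphenyl}acrylate | CCOC(=O)/C=C/c1cc(CC(=O)OCC)c(OCc2cc(CC(=O)OCC)c(OCc3ccc(O[Si](C(C)C)(C(C)C)C(C)C)c(OC)c3)c(OC)c2)c(OC)c1
F2 | step 8 | ethyl 2-diazo-2-(5-formyl-3-methoxy-2-{[3-methoxy-4-(triisopropylsilyloxy)benzyl]oxy}phenyl)acetate | CCOC(=O)C(=[N+]=[N-])c1cc(C=O)cc(OC)c1OCc1ccc(O[Si](C(C)C)(C(C)C)C(C)C)c(OC)c1
F3 | step 8 | ethyl (2R,3S)-5-formyl-7-methoxy-2-[3-methoxy-4-(triisopropylsilyloxy)phenyl]-2,3-dihydrobenzofuran-3-carboxylate | COc1cc([C@@H]2Oc3c(OC)cc(C=O)cc3[C@@H]2C(=O)OCC)ccc1O[Si](C(C)C)(C(C)C)C(C)C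
F4 | step 8 | ethyl (2R,3S)-5-(hydroxymethyl)-7-methoxy-2-[3-methoxy-4-(triisopropylsilyloxy)phenyl]-2,3-dihydrobenzofuran-3-carboxylate | COc1cc([C@@H]2Oc3c(OC)cc(CO)cc3[C@@H]2C(=O)OCC)ccc1O[Si](C(C)C)(C(C)C)C(C)C
F5 | step 8 | ethyl (2R,3S)-5-({4-[(E)-3-ethoxy-3-oxoprop-1-enyl]-2-iodo-6-methoxyphenoxy}methyl)-7-methoxy-2-[3-methoxy-4-(triisopropylsilyloxy)phenyl]-2,3-dihydrobenzofuran-3-carboxylate | COc1cc([C@@H]2Oc3c(OC)cc(COc4c(OC)cc(/C=C/C(=O)OCC)cc4I)cc3[C@@H]2C(=O)OCC)ccc1O[Si](C(C)C)(C(C)C)C(C)C
F6 | step 9 | cis,cis-triol: the (2R,3R),(2R,3R) C3 epimer of 16 | COc1cc([C@@H]2Oc3c(OC)cc([C@@H]4Oc5c(OC)cc(/C=C/CO)cc5[C@@H]4CO)cc3[C@@H]2CO)ccc1O[Si](C(C)C)(C(C)C)C(C)C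
F7 | step 9 | cis,cis-trialdehyde, (2R,3S) in both rings, (E)-enal side chain | COc1cc([C@@H]2Oc3c(OC)cc([C@@H]4Oc5c(OC)cc(/C=C/C=O)cc5[C@@H]4C=O)cc3[C@@H]2C=O)ccc1O[Si](C(C)C)(C(C)C)C(C)C
F8 | step 9 | trans,trans-trialdehyde, (2R,3R) in both rings, (E)-enal side chain | COc1cc([C@@H]2Oc3c(OC)cc([C@@H]4Oc5c(OC)cc(/C=C/C=O)cc5[C@H]4C=O)cc3[C@H]2C=O)ccc1O[Si](C(C)C)(C(C)C)C(C)C
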